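**Retrosynthetic overview**

1. The lactone C–O bond is never made by cyclisation, because a seco acid could close on the tertiary hydroxyl to give the six-membered lactone. Instead the oxepinone is closed at C3=C4 by ring-closing metathesis of an unprotected hydroxy acrylate.
2. The acrylate ester comes from intermolecular acylation of the secondary hydroxyl of an anti-diol with 2-(4-methylpent-3-enyl)acrylic acid (three steps from triethyl phosphonoacetate).
3. The anti-diol comes from a trans-epoxide by hydrolysis with inversion at the tertiary carbon; the epoxide comes from copper-catalysed vinylation of an epoxy triflate.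
4. One Sharpless epoxidation of 8-hydroxygeranyl acetate (from geranyl acetate) sets both stereocentres; no protecting groups are used and the acetate is carried from the start.
5. Ring order: the oxirane (step 2, opened in step 5) is temporary; the seven-membered lactone, the only ring of the target, is formed in the last step.

Assumption: the SMILES is read as the (6R,7S)-oxepinone (tertiary carbinol R, ring CH–O S, side-chain olefin E); geranyl acetate, triethyl phosphonoacetate and 5-bromo-2-methylpent-2-ene are bought.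

**Route**

Step 1
Reactants: 1 geranyl acetate, (2E)-3,7-dimethylocta-2,6-dien-1-yl acetate
Product: 2 (2E,6E)-8-hydroxy-3,7-dimethylocta-2,6-dien-1-yl acetate
Conditions: SeO2 (10 mol%), tBuOOH (70% aq., 3.5 equiv), salicylic acid (10 mol%), CH2Cl2, 20 °C
Reagents that add atoms: tert-butyl hydroperoxide, CC(C)(C)OO (oxygen source, relayed by catalytic selenium dioxide, O=[Se]=O)
Why: Catalytic SeO2 allylic oxidation (ene reaction then [2,3]-sigmatropic shift) hydroxylates the (E)-methyl group of the electron-rich 6,7-olefin and leaves the 2,3-olefin, deactivated by the allylic acetate, untouched; no stereocentre is formed.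

Step 2
Reactants: 2 (2E,6E)-8-hydroxy-3,7-dimethylocta-2,6-dien-1-yl acetate
Product: 3 (2E)-5-[(2S,3S)-3-(hydroxymethyl)-3-methyloxiran-2-yl]-3-methylpent-2-en-1-yl acetate
Conditions: Ti(OiPr)4 (10 mol%), L-(+)-diethyl tartrate (12 mol%), tBuOOH (anhydrous, 2 equiv), 4 Å molecular sieves, CH2Cl2, −20 °C
Reagents that add atoms: tert-butyl hydroperoxide, CC(C)(C)OO
Why: Katsuki–Sharpless asymmetric epoxidation, in which only the olefin of the free allylic alcohol is bound to the titanium tartrate and L-(+)-tartrate delivers oxygen to the face that gives the (2S,3S)-epoxide, so both stereocentres of the target are set in this one step.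

Step 3
Reactants: 3 (2E)-5-[(2S,3S)-3-(hydroxymethyl)-3-methyloxiran-2-yl]-3-methylpent-2-en-1-yl acetate
Product: 4 (2E)-3-methyl-5-[(2S,3S)-3-methyl-3-{[(trifluoromethanesulfonyl)oxy]methyl}oxiran-2-yl]pent-2-en-1-yl acetate
Conditions: Tf2O (1.2 equiv), 2,6-lutidine (1.5 equiv), CH2Cl2, −78 °C; cold NaHCO3 work-up, used at once
Reagents that add atoms: trifluoromethanesulfonic anhydride, O=S(=O)(OS(=O)(=O)C(F)(F)F)C(F)(F)F
Why: O-sulfonylation (triflate formation) of the primary alcohol at −78 °C with a hindered base makes C8 an electrophile without touching the epoxide or either stereocentre.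

Step 4
Reactants: 4 (2E)-3-methyl-5-[(2S,3S)-3-methyl-3-{[(trifluoromethanesulfonyl)oxy]methyl}oxiran-2-yl]pent-2-en-1-yl acetate
Product: 5 (2E)-3-methyl-5-[(2S,3S)-3-methyl-3-(prop-2-en-1-yl)oxiran-2-yl]pent-2-en-1-yl acetate
Conditions: CH2=CHMgBr (1.5 equiv), CuBr·SMe2 (10 mol%), THF, −78 to −50 °C
Reagents that add atoms: vinylmagnesium bromide, C=C[Mg]Br
Why: Copper-catalysed Grignard cross-coupling (SN2 displacement of a primary triflate), which at −78 °C is far faster than substitution of the allylic acetate, addition to the ester or opening of the trisubstituted epoxide, and which leaves both stereocentres unchanged.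

Step 5
Reactants: 5 (2E)-3-methyl-5-[(2S,3S)-3-methyl-3-(prop-2-en-1-yl)oxiran-2-yl]pent-2-en-1-yl acetate
Product: 6 (2E,6S,7R)-6,7-dihydroxy-3,7-dimethyldeca-2,9-dien-1-yl acetate
Conditions: HClO4 (3% aq.), THF, 0 °C
Reagents that add atoms: water, O
Why: Acid-catalysed epoxide hydrolysis, a borderline SN2 ring opening in which water attacks the protonated epoxide at the tertiary carbon anti to the C–O bond, so this centre is inverted (S to R) while the secondary carbinol keeps its oxygen and its S configuration, giving the anti-diol.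

Step 6
Reactants: 7 triethyl phosphonoacetate; 8 5-bromo-2-methylpent-2-ene
Product: 10 ethyl 2-(diethoxyphosphoryl)-6-methylhept-5-enoate (racemic), via sodium phosphonoacetate carbanion 9 (not isolated)
Conditions: NaH, DMF, 0 °C; then 8, 60 °C
Reagents that add atoms: none
Why: SN2 C-alkylation of the stabilised phosphonoacetate carbanion by the primary bromide (malonate-type alkylation); the new centre is racemic and is destroyed in the next step.

Step 7
Reactants: 10 ethyl 2-(diethoxyphosphoryl)-6-methylhept-5-enoate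
Product: 11 ethyl 6-methyl-2-methylidenehept-5-enoate
Conditions: HCHO (37% aq.), K2CO3, H2O, 70 °C
Reagents that add atoms: formaldehyde, C=O
Why: Horner–Wadsworth–Emmons methylenation with formaldehyde converts the α-alkyl phosphonoacetate into the 2-substituted acrylate.

Step 8
Reactants: 11 ethyl 6-methyl-2-methylidenehept-5-enoate
Product: 13 6-methyl-2-methylidenehept-5-enoic acid, via lithium 6-methyl-2-methylidenehept-5-enoate 12 (not isolated)
Conditions: LiOH·H2O, THF/H2O, 20 °C; then 1 M HCl
Reagents that add atoms: lithium hydroxide, [Li+].[OH-]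
Why: Saponification of the ethyl ester, followed by acidification to free the acrylic acid.

Step 9
Reactants: 13 6-methyl-2-methylidenehept-5-enoic acid; 6 (2E,6S,7R)-6,7-dihydroxy-3,7-dimethyldeca-2,9-dien-1-yl acetate
Product: 15 (2E,6S,7R)-1-acetoxy-7-hydroxy-3,7-dimethyldeca-2,9-dien-6-yl 6-methyl-2-methylidenehept-5-enoate, via mixed trichlorobenzoic anhydride 14 (not isolated)
Conditions: 2,4,6-Cl3C6H2COCl, Et3N, THF, 20 °C; then 6, DMAP, toluene, 45 °C
Reagents that add atoms: none
Why: Yamaguchi esterification, in which the activated mixed anhydride acylates the secondary hydroxyl while the tertiary hydroxyl is inert, so the acyl group is placed on the correct oxygen by an intermolecular, kinetically controlled step and no stereocentre is touched.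

Step 10
Reactants: 15 (2E,6S,7R)-1-acetoxy-7-hydroxy-3,7-dimethyldeca-2,9-dien-6-yl 6-methyl-2-methylidenehept-5-enoate
Product: 16 (6R,7S)-7-[(3E)-5-acetoxy-3-methylpent-3-en-1-yl]-6-hydroxy-6-methyl-3-(4-methylpent-3-en-1-yl)-6,7-dihydrooxepin-2(5H)-one (CNP0314901.1)
Conditions: second-generation Hoveyda–Grubbs catalyst RuCl2(H2IMes)(=CH-C6H4-2-OiPr) (10 mol%), toluene (2 mM), 80 °C, argon sparge
Reagents that add atoms: none
Why: Ring-closing olefin metathesis: the ruthenium alkylidene formed at the terminal vinyl group closes onto the 1,1-disubstituted acrylate with loss of ethene to give the seven-membered enoate, whose geometry is fixed by the ring, while the two trisubstituted olefins are too hindered to compete and the neutral medium leaves the stereocentres and the secondary ester in place.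

**Compound list**

1 | geranyl acetate, (2E)-3,7-dimethylocta-2,6-dien-1-yl acetate | CC(=O)OC/C=C(\C)CCC=C(C)C | starting material
2 | (2E,6E)-8-hydroxy-3,7-dimethylocta-2,6-dien-1-yl acetate | CC(=O)OC/C=C(\C)CC/C=C(\C)CO | intermediate
3 | (2E)-5-[(2S,3S)-3-(hydroxymethyl)-3-methyloxiran-2-yl]-3-methylpent-2-en-1-yl acetate | CC(=O)OC/C=C(\C)CC[C@@H]1O[C@@]1(C)CO | intermediate
4 | (2E)-3-methyl-5-[(2S,3S)-3-methyl-3-{[(trifluoromethanesulfonyl)oxy]methyl}oxiran-2-yl]pent-2-en-1-yl acetate | CC(=O)OC/C=C(\C)CC[C@@H]1O[C@@]1(C)COS(=O)(=O)C(F)(F)F | intermediate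
5 | (2E)-3-methyl-5-[(2S,3S)-3-methyl-3-(prop-2-en-1-yl)oxiran-2-yl]pent-2-en-1-yl acetate | CC(=O)OC/C=C(\C)CC[C@@H]1O[C@@]1(C)CC=C | intermediate
6 | (2E,6S,7R)-6,7-dihydroxy-3,7-dimethyldeca-2,9-dien-1-yl acetate | CC(=O)OC/C=C(\C)CC[C@H](O)[C@](C)(O)CC=C | intermediate
7 | triethyl phosphonoacetate | CCOC(=O)CP(=O)(OCC)OCC | starting material
8 | 5-bromo-2-methylpent-2-ene | CC(C)=CCCBr | starting material
9 | sodium salt of the triethyl phosphonoacetate carbanion | [Na+].CCOC(=O)[CH-]P(=O)(OCC)OCC | intermediate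
10 | ethyl 2-(diethoxyphosphoryl)-6-methylhept-5-enoate (racemic) | CCOC(=O)C(CCC=C(C)C)P(=O)(OCC)OCC | intermediate
11 | ethyl 6-methyl-2-methylidenehept-5-enoate | CCOC(=O)C(=C)CCC=C(C)C | intermediate
12 | lithium 6-methyl-2-methylidenehept-5-enoate | [Li+].[O-]C(=O)C(=C)CCC=C(C)C | intermediate
13 | 6-methyl-2-methylidenehept-5-enoic acid | OC(=O)C(=C)CCC=C(C)C | intermediate
14 | 6-methyl-2-methylidenehept-5-enoic 2,4,6-trichlorobenzoic anhydride | C=C(CCC=C(C)C)C(=O)OC(=O)c1c(Cl)cc(Cl)cc1Cl | intermediate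
15 | (2E,6S,7R)-1-acetoxy-7-hydroxy-3,7-dimethyldeca-2,9-dien-6-yl 6-methyl-2-methylidenehept-5-enoate | CC(=O)OC/C=C(\C)CC[C@H](OC(=O)C(=C)CCC=C(C)C)[C@](C)(O)CC=C | intermediate
16 | (6R,7S)-7-[(3E)-5-acetoxy-3-methylpent-3-en-1-yl]-6-hydroxy-6-methyl-3-(4-methylpent-3-en-1-yl)-6,7-dihydrooxepin-2(5H)-one | CC(=O)OC/C=C(\C)CC[C@@H]1OC(=O)C(CCC=C(C)C)=CC[C@@]1(C)O | target

**Step count and risks**

Total step count: 10. Longest linear sequence: 7 (steps 1, 2, 3, 4, 5, 9, 10).

Steps most likely to fail:

Step 4 (vinylation of the epoxy triflate). The triflate sits on a carbon next to a fully substituted epoxide carbon, and the Grignard reagent may attack the allylic acetate. The fallback sets out from compound 2 and comes back at compound 5. CBr4/PPh3 in CH2Cl2 at 0 °C converts 2 into (2E,6E)-8-bromo-3,7-dimethylocta-2,6-dien-1-yl acetate F1. Stille coupling with tributyl(vinyl)stannane (Pd2(dba)3, AsPh3, THF, 40 °C) then gives (2E,6E)-3,7-dimethyldeca-2,6,9-trien-1-yl acetate F2. Shi epoxidation with the L-fructose-derived enantiomer of the Shi ketone and KHSO5 (K2CO3 buffer, MeCN/dimethoxymethane, 0 °C) epoxidises only the electron-rich 6,7-olefin, from the same face as in step 2, to give 5.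

Step 9 (acylation of a hindered secondary alcohol by a hindered, polymerisable acrylic acid). The fallback sets out from compounds 10 and 6 and comes back at compound 15. LiOH in THF/H2O cleaves only the carboxylic ester of 10 to give 2-(diethoxyphosphoryl)-6-methylhept-5-enoic acid F3. DCC/DMAP in CH2Cl2 joins F3 to the secondary hydroxyl of 6 to give (2E,6S,7R)-1-acetoxy-7-hydroxy-3,7-dimethyldeca-2,9-dien-6-yl 2-(diethoxyphosphoryl)-6-methylhept-5-enoate F4. Horner–Wadsworth–Emmons methylenation of F4 with paraformaldehyde (LiCl, DBU, MeCN, 20 °C) then builds the acrylate on the ester and gives 15.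

Step 10 (ring-closing metathesis onto a 1,1-disubstituted acrylate). Closure may be slow, and the alkylidene could close onto the 2,3-olefin to give a cycloheptene, or dimerise. The fallback closes the same C3=C4 bond by intramolecular Horner–Wadsworth–Emmons olefination; it sets out from compound 4 and comes back at compound 16.
- 2-Lithio-1,3-dithiane (from 1,3-dithiane and n-BuLi, THF, −78 °C) displaces the triflate of 4 to give (2E)-5-[(2S,3S)-3-(1,3-dithian-2-ylmethyl)-3-methyloxiran-2-yl]-3-methylpent-2-en-1-yl acetate F5.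
- Hydrolysis as in step 5 gives (2E,6S,7R)-8-(1,3-dithian-2-yl)-6,7-dihydroxy-3,7-dimethyloct-2-en-1-yl acetate F6.
- DCC/DMAP esterification of its secondary hydroxyl with 2-(diethoxyphosphoryl)-6-methylhept-5-enoic acid F3 gives (2E,6S,7R)-1-acetoxy-8-(1,3-dithian-2-yl)-7-hydroxy-3,7-dimethyloct-2-en-6-yl 2-(diethoxyphosphoryl)-6-methylhept-5-enoate F7.
- MeI and CaCO3 in aqueous MeCN at 45 °C unmask the aldehyde to give (2E,6S,7R)-1-acetoxy-7-hydroxy-3,7-dimethyl-9-oxonon-2-en-6-yl 2-(diethoxyphosphoryl)-6-methylhept-5-enoate F8.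
- LiCl and iPr2NEt in MeCN at 1 mM close the seven-membered ring to 16.

Further compounds

F1 | step 4 | (2E,6E)-8-bromo-3,7-dimethylocta-2,6-dien-1-yl acetate | CC(=O)OC/C=C(\C)CC/C=C(\C)CBr
F2 | step 4 | (2E,6E)-3,7-dimethyldeca-2,6,9-trien-1-yl acetate | CC(=O)OC/C=C(\C)CC/C=C(\C)CC=C
F3 | step 9 | 2-(diethoxyphosphoryl)-6-methylhept-5-enoic acid | OC(=O)C(CCC=C(C)C)P(=O)(OCC)OCC
F4 | step 9 | (2E,6S,7R)-1-acetoxy-7-hydroxy-3,7-dimethyldeca-2,9-dien-6-yl 2-(diethoxyphosphoryl)-6-methylhept-5-enoate | CC(=O)OC/C=C(\C)CC[C@H](OC(=O)C(CCC=C(C)C)P(=O)(OCC)OCC)[C@](C)(O)CC=C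
F5 | step 10 | (2E)-5-[(2S,3S)-3-(1,3-dithian-2-ylmethyl)-3-methyloxiran-2-yl]-3-methylpent-2-en-1-yl acetate | CC(=O)OC/C=C(\C)CC[C@@H]1O[C@@]1(C)CC1SCCCS1
F6 | step 10 | (2E,6S,7R)-8-(1,3-dithian-2-yl)-6,7-dihydroxy-3,7-dimethyloct-2-en-1-yl acetate | CC(=O)OC/C=C(\C)CC[C@H](O)[C@](C)(O)CC1SCCCS1
F7 | step 10 | (2E,6S,7R)-1-acetoxy-8-(1,3-dithian-2-yl)-7-hydroxy-3,7-dimethyloct-2-en-6-yl 2-(diethoxyphosphoryl)-6-methylhept-5-enoate | CC(=O)OC/C=C(\C)CC[C@H](OC(=O)C(CCC=C(C)C)P(=O)(OCC)OCC)[C@](C)(O)CC1SCCCS1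
F8 | step 10 | (2E,6S,7R)-1-acetoxy-7-hydroxy-3,7-dimethyl-9-oxonon-2-en-6-yl 2-(diethoxyphosphoryl)-6-methylhept-5-enoate | CC(=O)OC/C=C(\C)CC[C@H](OC(=O)C(CCC=C(C)C)P(=O)(OCC)OCC)[C@](C)(O)CC=O
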